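**Plan**

- The six-membered ring of the hydrindane carries an equatorial C4–Br next to the quaternary C3a, with C3a and C7a trans. This is the pattern left when a C7a enol opens a bromonium ion at its tertiary carbon, so the central cut is C3a–C7a.
- Cuts, in retrosynthetic order: C1–C2 (a hydrogenated metathesis alkene), C7–CH3, the linker CH2–C(OH) bond to ring A (allylsilane plus ketone), C1 back to an ester carbon, then C3a–C7a. Ring A is cut the same way at CMe2–CH2.
- Forward: epoxy alcohol, epoxy keto ester, bromohydrin, bromocyclohexanone (first ring). The ring-A bromoketone is made by the same cyclisation. The two halves are joined, the cyclopentene is closed by metathesis, and the alkene is hydrogenated last.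
- Stereochemistry: Sharpless epoxidation with D-(−)-diethyl tartrate fixes C3a and C4 (and the ring-A C–Br). Bromide opening inverts the CH carbon, and the cyclisation retains the quaternary carbon by double inversion. C7a is thermodynamic.
- The ring-A carbinol comes from equatorial attack on the chair ketone, C7 from equatorial methyl delivery away from the axial C3a methyl, and C1 from hydrogenation directed by the C7 hydroxyl.

Key step: step 5

Remark: hydrindane locants used throughout are C1 (CH2 linker), C3a (methyl), C4 (bromine), C7 (carbinol) and C7a (ring-fusion H); the names of the last two compounds use them.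
Remark: the secondary C7 carbinol carried from the borohydride reduction to the Dess–Martin oxidation is drawn as the axial alcohol expected from equatorial hydride delivery; its epimer would converge at the ketone.
Remark: the two bromohydrin keto esters are drawn open-chain; a cyclic hemiketal tautomer, if present, would ionise to the same bromonium ion.

**Route**

Step 1
Reactants: 1 pent-1-en-4-yne
Product: 4 (E)-3-methylhexa-2,5-dien-1-ol, via alkenylalane 2 (not isolated), via lithium alanate 3 (not isolated)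
Conditions: Me3Al, Cp2ZrCl2 (20 mol%), CH2Cl2, 0 °C → rt; n-BuLi, THF, −78 °C; (CH2O)n, rt; aq. HCl
Reagents that add atoms: trimethylaluminium C[Al](C)C; paraformaldehyde (formaldehyde) C=O
Why: Negishi zirconium-catalysed carboalumination adds Me–Al syn and regioselectively across the terminal alkyne only, and the derived alanate is hydroxymethylated with retention, so the (E)-trisubstituted allylic alcohol should result.

Step 2
Reactants: 4 (E)-3-methylhexa-2,5-dien-1-ol
Product: 5 [(2R,3R)-3-methyl-3-(prop-2-en-1-yl)oxiran-2-yl]methanol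
Conditions: Ti(OiPr)4 (10 mol%), D-(−)-diethyl tartrate (12 mol%), t-BuOOH, 4 Å MS, CH2Cl2, −20 °C
Reagents that add atoms: tert-butyl hydroperoxide CC(C)(C)OO
Why: Sharpless asymmetric epoxidation oxidises only the allylic-alcohol olefin, and D-(−)-tartrate delivers oxygen to the face giving the (2R,3R)-epoxide (mirror image of the L-(+)-tartrate product of geraniol-type alcohols), which fixes the future C4 and C3a.

Step 3
Reactants: 5 [(2R,3R)-3-methyl-3-(prop-2-en-1-yl)oxiran-2-yl]methanol; 6 methyl acetoacetate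
Product: 9 methyl 5-[(2R,3R)-3-methyl-3-(prop-2-en-1-yl)oxiran-2-yl]-3-oxopentanoate, via epoxy triflate 7 (not isolated), via acetoacetate dianion 8 (not isolated)
Conditions: Tf2O, 2,6-lutidine, CH2Cl2, −78 °C; then dianion of 6 (NaH, n-BuLi, THF, 0 °C), −78 → −30 °C; AcOH
Reagents that add atoms: none
Why: Weiler dianion alkylation, in which the terminal carbanion displaces the primary triflate by SN2 at low temperature much faster than it attacks the fully substituted epoxide, so both epoxide stereocentres are carried through unchanged.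

Step 4
Reactants: 9 methyl 5-[(2R,3R)-3-methyl-3-(prop-2-en-1-yl)oxiran-2-yl]-3-oxopentanoate
Product: 10 methyl (6S,7R)-6-bromo-7-hydroxy-7-methyl-3-oxodec-9-enoate
Conditions: Li2NiBr4, THF, 0 °C → rt; pH 7 buffer
Reagents that add atoms: dilithium tetrabromonickelate [Li+].[Li+].[Ni+2].[Br-].[Br-].[Br-].[Br-]
Why: Regioselective SN2 epoxide opening by soft bromide at the less substituted carbon C6 with inversion should give the secondary bromide (6S) and leave the tertiary C7–O bond, and hence its configuration, intact.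

Step 5
Reactants: 10 methyl (6S,7R)-6-bromo-7-hydroxy-7-methyl-3-oxodec-9-enoate
Product: 12 methyl (1S,2S,3S)-3-bromo-2-methyl-6-oxo-2-(prop-2-en-1-yl)cyclohexane-1-carboxylate, via bromonium ion 11 (not isolated)
Conditions: SnCl4 (2.2 equiv), CH2Cl2, −78 → −20 °C; aq. NaHCO3
Reagents that add atoms: none
Why: SnCl4 chelates the β-keto ester (raising its enol content) and ionises the tertiary C7–OH with participation of the neighbouring bromine, so bromonium ion 11 forms with inversion at C7 and with C6 untouched, and the enol carbon C2 then opens it at the tertiary carbon anti to bromine. The closest known reaction type is the bromonium (cation–olefin) cyclisation terminated by a 1,3-dicarbonyl, with the bromonium ion generated enantiospecifically from a bromohydrin instead of from an alkene and a Br+ reagent. The bromocyclohexanone closes by a 6-endo opening of the bromonium ion (enol-endo) through a chair. The quaternary centre (C3a of the target) is set by the double inversion at C7 (net retention of the epoxidation-derived configuration, methyl axial, allyl equatorial), the C–Br centre (C4) is carried over from 10 and ends equatorial because it must be anti to the new ring bond, and the ester-bearing centre (C7a) equilibrates through the enol to the equatorial, trans position. The step needs C- rather than O-alkylation and an untouched allyl group: tin chelation favours the carbon terminus and an O-cyclised enol ether can re-ionise to the same bromonium ion, while the monosubstituted alkene cannot reach the cation in a ring larger than four and no Br+ source is present to attack it.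

Step 6
Reactants: 12 methyl (1S,2S,3S)-3-bromo-2-methyl-6-oxo-2-(prop-2-en-1-yl)cyclohexane-1-carboxylate
Product: 13 methyl (1S,2S,3S,6R)-3-bromo-6-hydroxy-2-methyl-2-(prop-2-en-1-yl)cyclohexane-1-carboxylate
Conditions: NaBH4, MeOH, −20 °C
Reagents that add atoms: none
Why: Chemoselective borohydride reduction of the ketone (ester and bromide inert) removes the acidic β-keto ester, with hydride expected on the equatorial side away from the axial C3a methyl to give the axial alcohol, a centre that is re-oxidised later.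

Step 7
Reactants: 13 methyl (1S,2S,3S,6R)-3-bromo-6-hydroxy-2-methyl-2-(prop-2-en-1-yl)cyclohexane-1-carboxylate
Product: 15 (1R,2S,3S,4S)-4-bromo-3-methyl-3-(prop-2-en-1-yl)-2-[3-(trimethylsilyl)prop-1-en-2-yl]cyclohexan-1-ol, via bis(silylmethyl) carbinol 14 (not isolated)
Conditions: Me3SiCH2MgCl, CeCl3, THF, −78 °C → rt; then SiO2, CH2Cl2
Reagents that add atoms: (trimethylsilyl)methylmagnesium chloride C[Si](C)(C)C[Mg]Cl
Why: Cerium-mediated double addition of Me3SiCH2 to the ester followed by Peterson elimination of the bis(silylmethyl) carbinol gives the 2-substituted allylsilane, the non-basic organocerium reagent tolerating the alkoxide, the secondary bromide and the α-stereocentre.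

Step 8
Reactants: 15 (1R,2S,3S,4S)-4-bromo-3-methyl-3-(prop-2-en-1-yl)-2-[3-(trimethylsilyl)prop-1-en-2-yl]cyclohexan-1-ol
Product: 16 triethyl{[(1R,2S,3S,4S)-4-bromo-3-methyl-3-(prop-2-en-1-yl)-2-[3-(trimethylsilyl)prop-1-en-2-yl]cyclohexyl]oxy}silane
Conditions: TESOTf, 2,6-lutidine, CH2Cl2, −78 → 0 °C
Reagents that add atoms: triethylsilyl trifluoromethanesulfonate CC[Si](CC)(CC)OS(=O)(=O)C(F)(F)F
Why: Silyl ether formation masks the hindered secondary hydroxyl so that TiCl4 generates no HCl in the coupling (which would protodesilylate the allylsilane) and a silyl-Prins pathway with the ketone is suppressed.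

Step 9
Reactants: 17 3-methylbut-2-en-1-ol
Product: 18 [(2R)-3,3-dimethyloxiran-2-yl]methanol
Conditions: Ti(OiPr)4, D-(−)-diethyl tartrate, t-BuOOH, 4 Å MS, CH2Cl2, −20 °C
Reagents that add atoms: tert-butyl hydroperoxide CC(C)(C)OO
Why: Sharpless asymmetric epoxidation with the same tartrate as in step 2 gives the (R)-epoxy alcohol, whose stereocentre becomes the ring-A C–Br carbon.

Step 10
Reactants: 18 [(2R)-3,3-dimethyloxiran-2-yl]methanol; 19 prop-2-en-1-yl 3-oxobutanoate (allyl acetoacetate)
Product: 22 prop-2-en-1-yl 5-[(2R)-3,3-dimethyloxiran-2-yl]-3-oxopentanoate, via epoxy triflate 20 (not isolated), via allyl acetoacetate dianion 21 (not isolated)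
Conditions: Tf2O, 2,6-lutidine, CH2Cl2, −78 °C; then dianion of 19 (NaH, n-BuLi, THF, 0 °C), −78 → −30 °C; AcOH
Reagents that add atoms: none
Why: Weiler dianion alkylation as in step 3, the primary triflate being displaced by the terminal carbanion without touching the epoxide.

Step 11
Reactants: 22 prop-2-en-1-yl 5-[(2R)-3,3-dimethyloxiran-2-yl]-3-oxopentanoate
Product: 23 prop-2-en-1-yl (6S)-6-bromo-7-hydroxy-7-methyl-3-oxooctanoate
Conditions: Li2NiBr4, THF, 0 °C → rt; pH 7 buffer
Reagents that add atoms: dilithium tetrabromonickelate [Li+].[Li+].[Ni+2].[Br-].[Br-].[Br-].[Br-]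
Why: SN2 opening of the trisubstituted epoxide by soft bromide at the secondary carbon with inversion, as in step 4, gives the (S)-bromide beside the tertiary alcohol.

Step 12
Reactants: 23 prop-2-en-1-yl (6S)-6-bromo-7-hydroxy-7-methyl-3-oxooctanoate
Product: 25 prop-2-en-1-yl (1S,3S)-3-bromo-2,2-dimethyl-6-oxocyclohexane-1-carboxylate, via bromonium ion 24 (not isolated)
Conditions: SnCl4 (2.2 equiv), CH2Cl2, −78 → −20 °C; aq. NaHCO3
Reagents that add atoms: none
Why: The same bromohydrin ionisation and 6-endo bromonium cyclisation as in step 5 closes the ring-A bromocyclohexanone with bromine equatorial (configuration carried from 23) and the ester settling equatorial through the enol.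

Step 13
Reactants: 25 prop-2-en-1-yl (1S,3S)-3-bromo-2,2-dimethyl-6-oxocyclohexane-1-carboxylate
Product: 27 (4S)-4-bromo-3,3-dimethylcyclohexan-1-one, via keto acid 26 (not isolated)
Conditions: Pd(PPh3)4 (5 mol%), morpholine, THF, rt
Reagents that add atoms: none
Why: Tsuji deallylation (π-allylpalladium formation, allyl transfer to morpholine) frees the β-keto acid, which decarboxylates at room temperature under conditions that leave an unactivated secondary bromide alone.

Step 14
Reactants: 16 triethyl{[(1R,2S,3S,4S)-4-bromo-3-methyl-3-(prop-2-en-1-yl)-2-[3-(trimethylsilyl)prop-1-en-2-yl]cyclohexyl]oxy}silane; 27 (4S)-4-bromo-3,3-dimethylcyclohexan-1-one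
Product: 29 (1R,2S,3S,4S)-4-bromo-2-{3-[(1S,4S)-4-bromo-1-hydroxy-3,3-dimethylcyclohexyl]prop-1-en-2-yl}-3-methyl-3-(prop-2-en-1-yl)cyclohexan-1-ol, via triethylsilyl ether 28 (not isolated)
Conditions: TiCl4, CH2Cl2, −78 °C; then HF·pyridine, THF, 0 °C → rt
Reagents that add atoms: none
Why: In this Hosomi–Sakurai allylation the TiCl4-activated ketone is attacked by the terminal carbon of the 2-substituted allylsilane (SE2′, which returns the same skeleton), and attack from the equatorial side, away from the axial C3 methyl of the bromine-equatorial chair, should place the new CH2 equatorial and the hydroxyl axial and cis to bromine, after which HF·pyridine frees the C7 hydroxyl.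

Step 15
Reactants: 29 (1R,2S,3S,4S)-4-bromo-2-{3-[(1S,4S)-4-bromo-1-hydroxy-3,3-dimethylcyclohexyl]prop-1-en-2-yl}-3-methyl-3-(prop-2-en-1-yl)cyclohexan-1-ol
Product: 30 (2S,3S,4S)-4-bromo-2-{3-[(1S,4S)-4-bromo-1-hydroxy-3,3-dimethylcyclohexyl]prop-1-en-2-yl}-3-methyl-3-(prop-2-en-1-yl)cyclohexan-1-one
Conditions: Dess–Martin periodinane, NaHCO3, CH2Cl2, 0 °C → rt
Reagents that add atoms: none
Why: Dess–Martin oxidation converts the only secondary alcohol into the ketone under buffered conditions (tertiary alcohol inert), and the α-centre C7a already holds its substituent in the thermodynamically preferred equatorial position.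

Step 16
Reactants: 30 (2S,3S,4S)-4-bromo-2-{3-[(1S,4S)-4-bromo-1-hydroxy-3,3-dimethylcyclohexyl]prop-1-en-2-yl}-3-methyl-3-(prop-2-en-1-yl)cyclohexan-1-one
Product: 31 (1R,2S,3S,4S)-4-bromo-2-{3-[(1S,4S)-4-bromo-1-hydroxy-3,3-dimethylcyclohexyl]prop-1-en-2-yl}-1,3-dimethyl-3-(prop-2-en-1-yl)cyclohexan-1-ol
Conditions: MeMgBr, CeCl3, THF, −78 °C
Reagents that add atoms: methylmagnesium bromide C[Mg]Br
Why: The weakly basic organocerium reagent adds to the enolisable β,γ-unsaturated ketone without deprotonation, and approach from the equatorial direction, away from the 1,3-diaxial C3a methyl, should give the equatorial methyl and axial hydroxyl of the target (7R).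

Step 17
Reactants: 31 (1R,2S,3S,4S)-4-bromo-2-{3-[(1S,4S)-4-bromo-1-hydroxy-3,3-dimethylcyclohexyl]prop-1-en-2-yl}-1,3-dimethyl-3-(prop-2-en-1-yl)cyclohexan-1-ol
Product: 32 (3aS,4S,7R,7aS)-4-bromo-1-{[(1S,4S)-4-bromo-1-hydroxy-3,3-dimethylcyclohexyl]methyl}-3a,7-dimethyl-3a,4,5,6,7,7a-hexahydro-3H-inden-7-ol
Conditions: Grubbs second-generation catalyst (10 mol%), CH2Cl2, 40 °C
Reagents that add atoms: none
Why: Ring-closing metathesis joins the allyl arm and the 1,1-disubstituted alkene, which are trans-diequatorial neighbours, into the trisubstituted cyclopentene with loss of ethene, free tertiary alcohols and alkyl bromides being tolerated.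

Step 18
Reactants: 32 (3aS,4S,7R,7aS)-4-bromo-1-{[(1S,4S)-4-bromo-1-hydroxy-3,3-dimethylcyclohexyl]methyl}-3a,7-dimethyl-3a,4,5,6,7,7a-hexahydro-3H-inden-7-ol
Product: 33 (1S,3aS,4S,7R,7aS)-4-bromo-1-{[(1S,4S)-4-bromo-1-hydroxy-3,3-dimethylcyclohexyl]methyl}-3a,7-dimethyloctahydro-1H-inden-7-ol
Conditions: [Ir(cod)(PCy3)(py)]PF6 (10 mol%), H2 (1 atm), CH2Cl2, rt
Reagents that add atoms: none
Why: In this hydroxyl-directed hydrogenation Crabtree's catalyst binds the axial C7 hydroxyl, which is homoallylic to C1=C2 and lies on the face of the angular methyl, and delivers hydrogen to that face, so C1 should receive H syn to the hydroxyl and keep the CH2 substituent on the opposite face (1S).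

**Compound list**

1 | pent-1-en-4-yne | C=CCC#C | starting material
2 | (E)-dimethyl(2-methylpenta-1,4-dien-1-yl)alane | C=CC/C(C)=C/[Al](C)C | intermediate (not isolated)
3 | lithium (E)-butyldimethyl(2-methylpenta-1,4-dien-1-yl)alanate | [Li+].C=CC/C(C)=C/[Al-](C)(C)CCCC | intermediate (not isolated)
4 | (E)-3-methylhexa-2,5-dien-1-ol | C=CC/C(C)=C/CO | intermediate
5 | [(2R,3R)-3-methyl-3-(prop-2-en-1-yl)oxiran-2-yl]methanol | OC[C@H]1O[C@]1(C)CC=C | intermediate
6 | methyl acetoacetate | COC(=O)CC(C)=O | starting material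
7 | [(2R,3R)-3-methyl-3-(prop-2-en-1-yl)oxiran-2-yl]methyl trifluoromethanesulfonate | O=S(=O)(OC[C@H]1O[C@]1(C)CC=C)C(F)(F)F | intermediate (not isolated)
8 | methyl acetoacetate dianion (sodium lithium salt, C4 carbanion) | [Li+].[Na+].COC(=O)C=C([O-])[CH2-] | intermediate (not isolated)
9 | methyl 5-[(2R,3R)-3-methyl-3-(prop-2-en-1-yl)oxiran-2-yl]-3-oxopentanoate | COC(=O)CC(=O)CC[C@H]1O[C@]1(C)CC=C | intermediate
10 | methyl (6S,7R)-6-bromo-7-hydroxy-7-methyl-3-oxodec-9-enoate | COC(=O)CC(=O)CC[C@H](Br)[C@@](O)(C)CC=C | intermediate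
11 | (2S,3S)-2-(5-methoxy-3,5-dioxopentyl)-3-methyl-3-(prop-2-en-1-yl)bromiranium | COC(=O)CC(=O)CC[C@@H]1[Br+][C@@]1(C)CC=C | intermediate (not isolated)
12 | methyl (1S,2S,3S)-3-bromo-2-methyl-6-oxo-2-(prop-2-en-1-yl)cyclohexane-1-carboxylate | COC(=O)[C@@H]1C(=O)CC[C@H](Br)[C@@]1(C)CC=C | intermediate
13 | methyl (1S,2S,3S,6R)-3-bromo-6-hydroxy-2-methyl-2-(prop-2-en-1-yl)cyclohexane-1-carboxylate | COC(=O)[C@@H]1[C@H](O)CC[C@H](Br)[C@@]1(C)CC=C | intermediate
14 | (1R,2S,3S,4S)-4-bromo-2-[2-hydroxy-1,3-bis(trimethylsilyl)propan-2-yl]-3-methyl-3-(prop-2-en-1-yl)cyclohexan-1-ol | C[Si](C)(C)CC(O)(C[Si](C)(C)C)[C@@H]1[C@H](O)CC[C@H](Br)[C@@]1(C)CC=C | intermediate (not isolated)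
15 | (1R,2S,3S,4S)-4-bromo-3-methyl-3-(prop-2-en-1-yl)-2-[3-(trimethylsilyl)prop-1-en-2-yl]cyclohexan-1-ol | C=C(C[Si](C)(C)C)[C@@H]1[C@H](O)CC[C@H](Br)[C@@]1(C)CC=C | intermediate
16 | triethyl{[(1R,2S,3S,4S)-4-bromo-3-methyl-3-(prop-2-en-1-yl)-2-[3-(trimethylsilyl)prop-1-en-2-yl]cyclohexyl]oxy}silane | C=C(C[Si](C)(C)C)[C@@H]1[C@H](O[Si](CC)(CC)CC)CC[C@H](Br)[C@@]1(C)CC=C | intermediate
17 | 3-methylbut-2-en-1-ol | CC(C)=CCO | starting material
18 | [(2R)-3,3-dimethyloxiran-2-yl]methanol | OC[C@H]1OC1(C)C | intermediate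
19 | prop-2-en-1-yl 3-oxobutanoate (allyl acetoacetate) | C=CCOC(=O)CC(C)=O | starting material
20 | [(2R)-3,3-dimethyloxiran-2-yl]methyl trifluoromethanesulfonate | O=S(=O)(OC[C@H]1OC1(C)C)C(F)(F)F | intermediate (not isolated)
21 | allyl acetoacetate dianion (sodium lithium salt, C4 carbanion) | [Li+].[Na+].C=CCOC(=O)C=C([O-])[CH2-] | intermediate (not isolated)
22 | prop-2-en-1-yl 5-[(2R)-3,3-dimethyloxiran-2-yl]-3-oxopentanoate | C=CCOC(=O)CC(=O)CC[C@H]1OC1(C)C | intermediate
23 | prop-2-en-1-yl (6S)-6-bromo-7-hydroxy-7-methyl-3-oxooctanoate | C=CCOC(=O)CC(=O)CC[C@H](Br)C(C)(C)O | intermediate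
24 | (2S)-3,3-dimethyl-2-[3,5-dioxo-5-(prop-2-en-1-yloxy)pentyl]bromiranium | C=CCOC(=O)CC(=O)CC[C@@H]1[Br+]C1(C)C | intermediate (not isolated)
25 | prop-2-en-1-yl (1S,3S)-3-bromo-2,2-dimethyl-6-oxocyclohexane-1-carboxylate | C=CCOC(=O)[C@@H]1C(=O)CC[C@H](Br)C1(C)C | intermediate
26 | (1S,3S)-3-bromo-2,2-dimethyl-6-oxocyclohexane-1-carboxylic acid | OC(=O)[C@@H]1C(=O)CC[C@H](Br)C1(C)C | intermediate (not isolated)
27 | (4S)-4-bromo-3,3-dimethylcyclohexan-1-one | O=C1CC[C@H](Br)C(C)(C)C1 | intermediate
28 | (1S,4S)-4-bromo-1-{2-[(1S,2S,3S,6R)-3-bromo-2-methyl-2-(prop-2-en-1-yl)-6-(triethylsilyloxy)cyclohexyl]prop-2-en-1-yl}-3,3-dimethylcyclohexan-1-ol | CC1(C)C[C@@](O)(CC(=C)[C@@H]2[C@H](O[Si](CC)(CC)CC)CC[C@H](Br)[C@@]2(C)CC=C)CC[C@@H]1Br | intermediate (not isolated)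
29 | (1R,2S,3S,4S)-4-bromo-2-{3-[(1S,4S)-4-bromo-1-hydroxy-3,3-dimethylcyclohexyl]prop-1-en-2-yl}-3-methyl-3-(prop-2-en-1-yl)cyclohexan-1-ol | CC1(C)C[C@@](O)(CC(=C)[C@@H]2[C@H](O)CC[C@H](Br)[C@@]2(C)CC=C)CC[C@@H]1Br | intermediate
30 | (2S,3S,4S)-4-bromo-2-{3-[(1S,4S)-4-bromo-1-hydroxy-3,3-dimethylcyclohexyl]prop-1-en-2-yl}-3-methyl-3-(prop-2-en-1-yl)cyclohexan-1-one | CC1(C)C[C@@](O)(CC(=C)[C@@H]2C(=O)CC[C@H](Br)[C@@]2(C)CC=C)CC[C@@H]1Br | intermediate
31 | (1R,2S,3S,4S)-4-bromo-2-{3-[(1S,4S)-4-bromo-1-hydroxy-3,3-dimethylcyclohexyl]prop-1-en-2-yl}-1,3-dimethyl-3-(prop-2-en-1-yl)cyclohexan-1-ol | CC1(C)C[C@@](O)(CC(=C)[C@@H]2[C@](C)(O)CC[C@H](Br)[C@@]2(C)CC=C)CC[C@@H]1Br | intermediate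
32 | (3aS,4S,7R,7aS)-4-bromo-1-{[(1S,4S)-4-bromo-1-hydroxy-3,3-dimethylcyclohexyl]methyl}-3a,7-dimethyl-3a,4,5,6,7,7a-hexahydro-3H-inden-7-ol | CC1(C)C[C@@](O)(CC2=CC[C@]3(C)[C@@H](Br)CC[C@@](C)(O)[C@@H]23)CC[C@@H]1Br | intermediate
33 | (1S,3aS,4S,7R,7aS)-4-bromo-1-{[(1S,4S)-4-bromo-1-hydroxy-3,3-dimethylcyclohexyl]methyl}-3a,7-dimethyloctahydro-1H-inden-7-ol (CNP0166978.1) | CC1(C)C[C@@](O)(C[C@@H]2CC[C@]3(C)[C@@H](Br)CC[C@@](C)(O)[C@@H]23)CC[C@@H]1Br | target

**Count and risks**

Total step count: 18. Longest linear sequence: 13 steps (steps 1–8, then 14–18); the ring-A branch (steps 9–13) joins at step 14.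

The three steps most likely to fail:

Step 5 (key cyclisation). The ionisation may be diverted: the keto ester oxygen rather than the enol carbon may trap the cation, chloride from the Lewis acid may capture it, or the substrate may rest as a cyclic hemiketal or enol ether that does not ionise. The fallback separates installation of the leaving group from ring closure. Bromohydrin 10 is treated with HCl (4 M in dioxane, CH2Cl2, 0 °C), which should exchange the tertiary hydroxyl for chloride with retention through the bromonium ion and give methyl (6S,7R)-6-bromo-7-chloro-7-methyl-3-oxodec-9-enoate F1. F1 is then dissolved in hexafluoroisopropanol at room temperature, a strongly ionising and non-nucleophilic medium in which the tertiary chloride should leave with bromine participation and the keto ester enol should close the ring without any metal halide. The sequence returns to the route at 12.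

Step 14 (allylsilane–ketone coupling). The face of the ketone that is attacked depends on which chair of 27 reacts; 4-halocyclohexanones populate the bromine-axial chair appreciably, and equatorial attack on that chair would give the epimeric ring-A carbinol, so facial selectivity may be poor. The fallback carries out the allylation on the undecarboxylated keto ester 25, whose equatorial ester locks bromine equatorial and chelates titanium. Allylsilane 16 and 25 with TiCl4 (CH2Cl2, −78 °C) should give prop-2-en-1-yl (1S,3S,6S)-3-bromo-6-{2-[(1S,2S,3S,6R)-3-bromo-2-methyl-2-(prop-2-en-1-yl)-6-(triethylsilyloxy)cyclohexyl]prop-2-en-1-yl}-6-hydroxy-2,2-dimethylcyclohexane-1-carboxylate F2. Pd(PPh3)4 and morpholine remove the allyl group to give the corresponding carboxylic acid, (1S,3S,6S)-3-bromo-6-{2-[(1S,2S,3S,6R)-3-bromo-2-methyl-2-(prop-2-en-1-yl)-6-(triethylsilyloxy)cyclohexyl]prop-2-en-1-yl}-6-hydroxy-2,2-dimethylcyclohexane-1-carboxylic acid F3. Photocatalytic hydrodecarboxylation (9-mesityl-10-methylacridinium salt, catalytic diphenyl disulfide, 2,6-lutidine, trifluoroethanol, blue light) then replaces CO2H by H. The sequence returns to the route at 28, which is desilylated to 29 as in step 14.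

Step 18 (directed hydrogenation). The ring-A tertiary hydroxyl is also homoallylic to C1=C2 and sits on a freely rotating arm; it may bind iridium and deliver hydrogen to the open face opposite the angular methyl, eroding facial selectivity at C1. The fallback removes the competing director. Diol 32 is silylated at the less hindered ring-A hydroxyl with N-(trimethylsilyl)imidazole (1.1 equiv, CH2Cl2, 0 °C) to give the ring-A trimethylsilyl ether of 32, {[(1S,4S)-4-bromo-1-{[(3aS,4S,7R,7aS)-4-bromo-7-hydroxy-3a,7-dimethyl-3a,4,5,6,7,7a-hexahydro-3H-inden-1-yl]methyl}-3,3-dimethylcyclohexyl]oxy}trimethylsilane F4. Hydrogenation of F4 with Crabtree's catalyst, now directed only by the C7 hydroxyl, should give the ring-A trimethylsilyl ether of 33, {[(1S,4S)-4-bromo-1-{[(1S,3aS,4S,7R,7aS)-4-bromo-7-hydroxy-3a,7-dimethyloctahydro-1H-inden-1-yl]methyl}-3,3-dimethylcyclohexyl]oxy}trimethylsilane F5. K2CO3 in methanol removes the silyl group, and the sequence returns to the route at 33.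

Further compounds
F1 | step 5 | methyl (6S,7R)-6-bromo-7-chloro-7-methyl-3-oxodec-9-enoate | COC(=O)CC(=O)CC[C@H](Br)[C@@](Cl)(C)CC=C
F2 | step 14 | prop-2-en-1-yl (1S,3S,6S)-3-bromo-6-{2-[(1S,2S,3S,6R)-3-bromo-2-methyl-2-(prop-2-en-1-yl)-6-(triethylsilyloxy)cyclohexyl]prop-2-en-1-yl}-6-hydroxy-2,2-dimethylcyclohexane-1-carboxylate | C=CCOC(=O)[C@@H]1[C@@](O)(CC(=C)[C@@H]2[C@H](O[Si](CC)(CC)CC)CC[C@H](Br)[C@@]2(C)CC=C)CC[C@H](Br)C1(C)C
F3 | step 14 | (1S,3S,6S)-3-bromo-6-{2-[(1S,2S,3S,6R)-3-bromo-2-methyl-2-(prop-2-en-1-yl)-6-(triethylsilyloxy)cyclohexyl]prop-2-en-1-yl}-6-hydroxy-2,2-dimethylcyclohexane-1-carboxylic acid | OC(=O)[C@@H]1[C@@](O)(CC(=C)[C@@H]2[C@H](O[Si](CC)(CC)CC)CC[C@H](Br)[C@@]2(C)CC=C)CC[C@H](Br)C1(C)C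
F4 | step 18 | {[(1S,4S)-4-bromo-1-{[(3aS,4S,7R,7aS)-4-bromo-7-hydroxy-3a,7-dimethyl-3a,4,5,6,7,7a-hexahydro-3H-inden-1-yl]methyl}-3,3-dimethylcyclohexyl]oxy}trimethylsilane | CC1(C)C[C@@](O[Si](C)(C)C)(CC2=CC[C@]3(C)[C@@H](Br)CC[C@@](C)(O)[C@@H]23)CC[C@@H]1Br
F5 | step 18 | {[(1S,4S)-4-bromo-1-{[(1S,3aS,4S,7R,7aS)-4-bromo-7-hydroxy-3a,7-dimethyloctahydro-1H-inden-1-yl]methyl}-3,3-dimethylcyclohexyl]oxy}trimethylsilane | CC1(C)C[C@@](O[Si](C)(C)C)(C[C@@H]2CC[C@]3(C)[C@@H](Br)CC[C@@](C)(O)[C@@H]23)CC[C@@H]1Br
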